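A direct plan would first mono-acylate 2,4,6-trihydroxybenzaldehyde A1 at O4 and reduce the product to the salicyl alcohol A2.
Ring C would be closed by hetero-Diels–Alder reaction of the quinone methide from A2 with a chiral aryl allene A3.
Alkene cleavage of the adduct A4 would give the flavan-3-one A5; reduction to the cis alcohol and debenzylation would follow.
Weak: the mono-acylation of a triphenol, since over-acylation or acyl transfer would undo the only control over O7.
Weak: the cycloaddition, since quinone methide oligomerisation and the axial-to-central chirality transfer would be unproven.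
Weak: the passage through A5, since C2 (benzylic, α to oxygen and to the ketone) would be prone to epimerisation.

**Strategy.** The target is read as a C-aryl glycoside: the bond between C2 of ring C and ring B is disconnected, leaving an enantiopure chroman-2,3-diol (a benzo-fused, sugar-like lactol) and a ring B boronic acid. In the key step the aryl group is delivered from boron held on O3 to the C2 oxocarbenium ion, which joins the fragments and sets C2 cis to C3 in one operation; C3 comes from methyl (R)-glycidate. The feature exploited on ring A is the mirror symmetry of a 2-substituted phloroglucinol: O1 and O5 are equivalent before lactonisation and O7 is unique, so the gallate position is fixed by symmetry. No phenol-selective acylation, cycloaddition or flavan-3-one is needed.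

Key step: step 8

Remark: lactol 11 is carried as its anomeric mixture, because the anomers interconvert through the open hydroxy aldehyde under the conditions of step 8.

**Step 1**
Reactants: 1 benzene-1,3,5-triol (phloroglucinol)
Product: 2 5-[(triisopropylsilyl)oxy]benzene-1,3-diol
Conditions: 1 (3 equiv), i-Pr3SiCl (1 equiv), imidazole, DMF, 0 °C → rt; excess 1 removed by aqueous wash
Reagents that add atoms: chlorotriisopropylsilane, CC(C)[Si](Cl)(C(C)C)C(C)C
Why: O-Silylation of a threefold-symmetric triol, in which only the degree of silylation has to be controlled (excess of the cheap, water-soluble triol), should give the mono-silyl ether whose silylated oxygen later becomes O7; no stereocentre is formed.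

**Step 2**
Reactants: 2 5-[(triisopropylsilyl)oxy]benzene-1,3-diol
Product: 3 [3,5-bis(methoxymethoxy)phenoxy]triisopropylsilane
Conditions: MOMCl (2.6 equiv), i-Pr2NEt (3 equiv), CH2Cl2, 0 °C → rt
Reagents that add atoms: chloromethyl methyl ether, COCCl
Why: O-Alkylation of both remaining phenols with the α-chloro ether (Williamson-type acetal formation) should give the bis-MOM ether, whose two acetals direct the next metalation and later become O1 and O5.

**Step 3**
Reactants: 3 [3,5-bis(methoxymethoxy)phenoxy]triisopropylsilane; 4 methyl (2R)-oxirane-2-carboxylate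
Product: 7 methyl (2R)-3-{2,6-bis(methoxymethoxy)-4-[(triisopropylsilyl)oxy]phenyl}-2-hydroxypropanoate, via aryllithium 5 (not isolated), via arylmagnesium bromide 6 (not isolated)
Conditions: n-BuLi (1.1 equiv), THF, 0 °C; MgBr2·OEt2 (1.05 equiv); CuI (10 mol %), then 4 (1.2 equiv), −40 → −10 °C; aq NH4Cl
Reagents that add atoms: none
Why: Directed ortho-metalation between the two cooperating MOM ethers (the bulky silyl ether does not direct), transmetalation to magnesium and copper-catalysed SN2 opening of the glycidic ester at its terminal carbon should give the aryllactate; the C–O bond of the stereocentre is not broken, so the (R) centre of 4 is carried over unchanged and becomes C3.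

**Step 4**
Reactants: 7 methyl (2R)-3-{2,6-bis(methoxymethoxy)-4-[(triisopropylsilyl)oxy]phenyl}-2-hydroxypropanoate
Product: 9 (3R)-3,5-dihydroxy-7-[(triisopropylsilyl)oxy]-3,4-dihydro-2H-chromen-2-one, via triol ester 8 (not isolated)
Conditions: HCl (1.25 M in MeOH), 0 °C → rt; concentrate; p-TsOH·H2O (5 mol %), PhMe, 70 °C
Reagents that add atoms: none
Why: Acid-catalysed acetal cleavage frees two phenols that are equivalent by symmetry and lactonisation (intramolecular transesterification) by either one gives the same dihydrocoumarin, so O1 and O5 are told apart without any phenol-selective reagent and the silyl ether is left at O7; C3 is not enolised under acid.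

**Step 5**
Reactants: 9 (3R)-3,5-dihydroxy-7-[(triisopropylsilyl)oxy]-3,4-dihydro-2H-chromen-2-one
Product: 10 (3R)-5-(benzyloxy)-3-hydroxy-7-[(triisopropylsilyl)oxy]-3,4-dihydro-2H-chromen-2-one
Conditions: BnOH (1.2 equiv), PPh3 (1.3 equiv), DIAD (1.3 equiv), THF, 0 °C → rt
Reagents that add atoms: benzyl alcohol, OCc1ccccc1
Why: Mitsunobu etherification alkylates only the acidic phenol with the primary alcohol, while the secondary 3-hydroxyl is neither acidic enough to act as the nucleophile nor activated as fast as benzyl alcohol, and the neutral conditions spare the aryl lactone and C3.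

**Step 6**
Reactants: 10 (3R)-5-(benzyloxy)-3-hydroxy-7-[(triisopropylsilyl)oxy]-3,4-dihydro-2H-chromen-2-one
Product: 11 (3R)-5-(benzyloxy)-7-[(triisopropylsilyl)oxy]-3,4-dihydro-2H-chromene-2,3-diol (anomeric mixture at C2)
Conditions: i-Bu2AlH (3.2 equiv), CH2Cl2, −78 °C; aq potassium sodium tartrate
Reagents that add atoms: none
Why: Half-reduction of the lactone with the aluminium hydride at −78 °C, where the tetrahedral aluminium alkoxide is stable until work-up, should stop at the lactol, which stays closed as the cyclic hemiacetal so that the α-hydroxy aldehyde is not exposed; C3 is untouched and C2 is obtained as an anomeric mixture.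

**Step 7**
Reactants: 12 5-bromo-1,2,3-tris(benzyloxy)benzene
Product: 14 [3,4,5-tris(benzyloxy)phenyl]boronic acid, via aryllithium 13 (not isolated)
Conditions: n-BuLi (1.05 equiv), THF, −78 °C; B(Oi-Pr)3 (1.5 equiv), −78 °C → rt; 1 M HCl
Reagents that add atoms: triisopropyl borate, CC(C)OB(OC(C)C)OC(C)C; water, O
Why: Bromine–lithium exchange at −78 °C is faster than benzylic deprotonation, and trapping of the aryllithium with the borate ester followed by hydrolysis (electrophilic borylation) should give the boronic acid.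

**Step 8**
Reactants: 11 (3R)-5-(benzyloxy)-7-[(triisopropylsilyl)oxy]-3,4-dihydro-2H-chromene-2,3-diol; 14 [3,4,5-tris(benzyloxy)phenyl]boronic acid
Product: 16 (2R,3R)-5-(benzyloxy)-2-[3,4,5-tris(benzyloxy)phenyl]-7-[(triisopropylsilyl)oxy]-3,4-dihydro-2H-chromen-3-ol, via cyclic arylboronate 15 (not isolated)
Conditions: 14 (1.5 equiv), 4 Å MS, CH2Cl2, rt; then BF3·OEt2 (2 equiv), −40 → 0 °C; aq NaHCO3
Reagents that add atoms: none
Why: Proposed new method: the cis-lactol anomer of 11 condenses with the boronic acid to the 2,3-O-arylboronate 15; BF3 then ionises the C2–O bond, leaving the aryl group on a borate that stays bound to O3, and the electron-rich ipso carbon (para to a benzyloxy group) migrates from boron to C2 of the chroman-2-ylium ion through a five-membered transition state. The closest known reaction types are the Petasis borono-Mannich reaction of α-hydroxy aldehydes and the hydroxyl-directed addition of aryl boronates to cyclic N-acyliminium ions, which gives 2,3-cis products; aryl transfer from boron to the oxocarbenium ions of chromene acetals is also known. No ring is closed: ring C is already present and the step forms the C2–C1′ bond that joins ring B. C2 is set by the tether, since an aryl group bound through O3 can only reach the face of C2 on which O3 lies, so aryl and 3-OH come out cis (2R,3R), while C3 is carried from the glycidate. The step needs this facial selectivity, secured by the free 3-OH kept open in step 5, and site selectivity on ring B, secured by ipso substitution at boron. Intermolecular attack of ring A on the cation is disfavoured by the intramolecular delivery and by the benzyl ether at O5.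

**Step 9**
Reactants: 16 (2R,3R)-5-(benzyloxy)-2-[3,4,5-tris(benzyloxy)phenyl]-7-[(triisopropylsilyl)oxy]-3,4-dihydro-2H-chromen-3-ol; 17 3,4,5-tris(benzyloxy)benzoyl chloride
Product: 19 (2R,3R)-5-(benzyloxy)-3-hydroxy-2-[3,4,5-tris(benzyloxy)phenyl]-3,4-dihydro-2H-chromen-7-yl 3,4,5-tris(benzyloxy)benzoate, via ammonium phenoxide 18 (not isolated)
Conditions: TBAF (1.05 equiv), THF, 0 °C; cool to −40 °C, then 17 (1.2 equiv), −40 → 0 °C
Reagents that add atoms: none
Why: Fluoride cleaves the aryl silyl ether to the phenoxide, which is acylated in the same flask by the acid chloride (O-acylation of a phenoxide), while the neutral secondary 3-hydroxyl does not react without an acyl-transfer catalyst; with O5 benzylated the ester can only form at O7 and no stereocentre is affected.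

**Step 10**
Reactants: 19 (2R,3R)-5-(benzyloxy)-3-hydroxy-2-[3,4,5-tris(benzyloxy)phenyl]-3,4-dihydro-2H-chromen-7-yl 3,4,5-tris(benzyloxy)benzoate
Product: 20 epigallocatechin 7-O-gallate, (2R,3R)-3,5-dihydroxy-2-(3,4,5-trihydroxyphenyl)-3,4-dihydro-2H-chromen-7-yl 3,4,5-trihydroxybenzoate
Conditions: H2 (1 atm), 20% Pd(OH)2/C, THF/MeOH, rt
Reagents that add atoms: none
Why: Palladium-catalysed hydrogenolysis should cleave the seven benzyl ethers while the aryl ester, the ring ether and both stereocentres stay intact, giving the target.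

**Compound list**
1 | benzene-1,3,5-triol (phloroglucinol) | Oc1cc(O)cc(O)c1 | starting material
2 | 5-[(triisopropylsilyl)oxy]benzene-1,3-diol | CC(C)[Si](Oc1cc(O)cc(O)c1)(C(C)C)C(C)C | intermediate
3 | [3,5-bis(methoxymethoxy)phenoxy]triisopropylsilane | COCOc1cc(OCOC)cc(O[Si](C(C)C)(C(C)C)C(C)C)c1 | intermediate
4 | methyl (2R)-oxirane-2-carboxylate | COC(=O)[C@H]1CO1 | starting material
5 | {2,6-bis(methoxymethoxy)-4-[(triisopropylsilyl)oxy]phenyl}lithium | [Li]c1c(OCOC)cc(O[Si](C(C)C)(C(C)C)C(C)C)cc1OCOC | intermediate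
6 | {2,6-bis(methoxymethoxy)-4-[(triisopropylsilyl)oxy]phenyl}magnesium bromide | Br[Mg]c1c(OCOC)cc(O[Si](C(C)C)(C(C)C)C(C)C)cc1OCOC | intermediate
7 | methyl (2R)-3-{2,6-bis(methoxymethoxy)-4-[(triisopropylsilyl)oxy]phenyl}-2-hydroxypropanoate | COC(=O)[C@H](O)Cc1c(OCOC)cc(O[Si](C(C)C)(C(C)C)C(C)C)cc1OCOC | intermediate
8 | methyl (2R)-3-{2,6-dihydroxy-4-[(triisopropylsilyl)oxy]phenyl}-2-hydroxypropanoate | COC(=O)[C@H](O)Cc1c(O)cc(O[Si](C(C)C)(C(C)C)C(C)C)cc1O | intermediate
9 | (3R)-3,5-dihydroxy-7-[(triisopropylsilyl)oxy]-3,4-dihydro-2H-chromen-2-one | O=C1Oc2cc(O[Si](C(C)C)(C(C)C)C(C)C)cc(O)c2C[C@H]1O | intermediate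
10 | (3R)-5-(benzyloxy)-3-hydroxy-7-[(triisopropylsilyl)oxy]-3,4-dihydro-2H-chromen-2-one | O=C1Oc2cc(O[Si](C(C)C)(C(C)C)C(C)C)cc(OCc3ccccc3)c2C[C@H]1O | intermediate
11 | (3R)-5-(benzyloxy)-7-[(triisopropylsilyl)oxy]-3,4-dihydro-2H-chromene-2,3-diol (anomeric mixture at C2) | OC1Oc2cc(O[Si](C(C)C)(C(C)C)C(C)C)cc(OCc3ccccc3)c2C[C@H]1O | intermediate
12 | 5-bromo-1,2,3-tris(benzyloxy)benzene | Brc1cc(OCc2ccccc2)c(OCc2ccccc2)c(OCc2ccccc2)c1 | starting material
13 | [3,4,5-tris(benzyloxy)phenyl]lithium | [Li]c1cc(OCc2ccccc2)c(OCc2ccccc2)c(OCc2ccccc2)c1 | intermediate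
14 | [3,4,5-tris(benzyloxy)phenyl]boronic acid | OB(O)c1cc(OCc2ccccc2)c(OCc2ccccc2)c(OCc2ccccc2)c1 | intermediate
15 | (2S,3R)-5-(benzyloxy)-7-[(triisopropylsilyl)oxy]-3,4-dihydro-2H-chromene-2,3-diyl [3,4,5-tris(benzyloxy)phenyl]boronate (cis-fused cyclic boronate) | CC(C)[Si](Oc1cc(OCc2ccccc2)c2c(c1)O[C@@H]1OB(c3cc(OCc4ccccc4)c(OCc4ccccc4)c(OCc4ccccc4)c3)O[C@@H]1C2)(C(C)C)C(C)C | intermediate
16 | (2R,3R)-5-(benzyloxy)-2-[3,4,5-tris(benzyloxy)phenyl]-7-[(triisopropylsilyl)oxy]-3,4-dihydro-2H-chromen-3-ol | CC(C)[Si](Oc1cc(OCc2ccccc2)c2c(c1)O[C@H](c1cc(OCc3ccccc3)c(OCc3ccccc3)c(OCc3ccccc3)c1)[C@H](O)C2)(C(C)C)C(C)C | intermediate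
17 | 3,4,5-tris(benzyloxy)benzoyl chloride | O=C(Cl)c1cc(OCc2ccccc2)c(OCc2ccccc2)c(OCc2ccccc2)c1 | starting material
18 | tetrabutylammonium (2R,3R)-5-(benzyloxy)-3-hydroxy-2-[3,4,5-tris(benzyloxy)phenyl]-3,4-dihydro-2H-chromen-7-olate | CCCC[N+](CCCC)(CCCC)CCCC.[O-]c1cc(OCc2ccccc2)c2c(c1)O[C@H](c1cc(OCc3ccccc3)c(OCc3ccccc3)c(OCc3ccccc3)c1)[C@H](O)C2 | intermediate
19 | (2R,3R)-5-(benzyloxy)-3-hydroxy-2-[3,4,5-tris(benzyloxy)phenyl]-3,4-dihydro-2H-chromen-7-yl 3,4,5-tris(benzyloxy)benzoate | O=C(Oc1cc(OCc2ccccc2)c2c(c1)O[C@H](c1cc(OCc3ccccc3)c(OCc3ccccc3)c(OCc3ccccc3)c1)[C@H](O)C2)c1cc(OCc2ccccc2)c(OCc2ccccc2)c(OCc2ccccc2)c1 | intermediate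
20 | epigallocatechin 7-O-gallate, (2R,3R)-3,5-dihydroxy-2-(3,4,5-trihydroxyphenyl)-3,4-dihydro-2H-chromen-7-yl 3,4,5-trihydroxybenzoate | O=C(Oc1cc(O)c2c(c1)O[C@H](c1cc(O)c(O)c(O)c1)[C@H](O)C2)c1cc(O)c(O)c(O)c1 | target

**Count and risks**
Total steps: 10. Longest linear sequence: 9 (steps 1–6, 8, 9, 10); step 7 is a one-step branch.

Step 8 (proposed new method). The aryl transfer from boron may fail to outrun undirected intermolecular attack on the cation, proton loss at C3 (isomerisation towards the chroman-3-one) or protodeboronation, so that cis selectivity or the integrity of C3 would erode. The fallback uses known chemistry, sets out from lactone 10 and returns at 16. Opening of 10 with MeNH(OMe)·HCl and i-PrMgCl should give the Weinreb amide, (2R)-3-{2-(benzyloxy)-6-hydroxy-4-[(triisopropylsilyl)oxy]phenyl}-2-hydroxy-N-methoxy-N-methylpropanamide F1. After deprotonation of its two hydroxyls with MeMgBr, aryllithium 13 should give the α-hydroxy ketone F2. Chelation-controlled reduction with Zn(BH4)2 should give the anti (1S,2R) diol F3. Orthoester cyclisation (HC(OEt)3, PPTS, 60 °C) then closes ring C through the dioxolanylium ion, the phenol attacking the benzylic carbon with inversion, to give the cis 3-O-formate F4. Mild methanolysis (NaHCO3, MeOH) of the formate returns 16.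

Step 3. The di-ortho-substituted arylmagnesium species may open the epoxide slowly, so that attack on the ester or bromohydrin formation by magnesium bromide could compete. The fallback sets out from 3 and returns at 9. Aryllithium 5 is quenched with DMF to give 2,6-bis(methoxymethoxy)-4-[(triisopropylsilyl)oxy]benzaldehyde F5. Horner–Wadsworth–Emmons reaction with methyl 2-acetoxy-2-(dimethoxyphosphoryl)acetate (LiCl, DBU, MeCN) should give the enol acetate F6. Asymmetric hydrogenation with [Rh(cod)((R,R)-Et-DuPHOS)]OTf under H2 should give the (2R)-acetoxy ester F7; the ligand enantiomer would be chosen to give the (R) sense. F7 is taken straight into the acidic methanol and lactonisation conditions of step 4, which also remove the acetate, to give 9.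

Step 5. The Mitsunobu reagents may also activate the secondary α-hydroxyl (intermolecular aryl ether formation with inversion at C3), or the phenoxide may open the aryl lactone. The fallback sets out from 9 and returns at 11, moving the benzylation to a base-stable acetal. Reduction of 9 with i-Bu2AlH gives the lactol triol F8, which HCl (cat.) in MeOH converts into the methyl acetal F9. Williamson benzylation of the phenol alone (BnBr, K2CO3, acetone) gives the benzyl ether F10, and acetal hydrolysis (AcOH/H2O/THF, 40 °C) returns lactol 11.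

**Further compounds**
F1 | step 8 | (2R)-3-{2-(benzyloxy)-6-hydroxy-4-[(triisopropylsilyl)oxy]phenyl}-2-hydroxy-N-methoxy-N-methylpropanamide | CON(C)C(=O)[C@H](O)Cc1c(O)cc(O[Si](C(C)C)(C(C)C)C(C)C)cc1OCc1ccccc1
F2 | step 8 | (2R)-3-{2-(benzyloxy)-6-hydroxy-4-[(triisopropylsilyl)oxy]phenyl}-2-hydroxy-1-[3,4,5-tris(benzyloxy)phenyl]propan-1-one | O=C(c1cc(OCc2ccccc2)c(OCc2ccccc2)c(OCc2ccccc2)c1)[C@H](O)Cc1c(O)cc(O[Si](C(C)C)(C(C)C)C(C)C)cc1OCc1ccccc1
F3 | step 8 | (1S,2R)-3-{2-(benzyloxy)-6-hydroxy-4-[(triisopropylsilyl)oxy]phenyl}-1-[3,4,5-tris(benzyloxy)phenyl]propane-1,2-diol | O[C@@H](c1cc(OCc2ccccc2)c(OCc2ccccc2)c(OCc2ccccc2)c1)[C@H](O)Cc1c(O)cc(O[Si](C(C)C)(C(C)C)C(C)C)cc1OCc1ccccc1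
F4 | step 8 | (2R,3R)-5-(benzyloxy)-2-[3,4,5-tris(benzyloxy)phenyl]-7-[(triisopropylsilyl)oxy]-3,4-dihydro-2H-chromen-3-yl formate | CC(C)[Si](Oc1cc(OCc2ccccc2)c2c(c1)O[C@H](c1cc(OCc3ccccc3)c(OCc3ccccc3)c(OCc3ccccc3)c1)[C@H](OC=O)C2)(C(C)C)C(C)C
F5 | step 3 | 2,6-bis(methoxymethoxy)-4-[(triisopropylsilyl)oxy]benzaldehyde | O=Cc1c(OCOC)cc(O[Si](C(C)C)(C(C)C)C(C)C)cc1OCOC
F6 | step 3 | methyl (2Z)-2-(acetyloxy)-3-{2,6-bis(methoxymethoxy)-4-[(triisopropylsilyl)oxy]phenyl}prop-2-enoate | COC(=O)/C(OC(C)=O)=C/c1c(OCOC)cc(O[Si](C(C)C)(C(C)C)C(C)C)cc1OCOC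
F7 | step 3 | methyl (2R)-2-(acetyloxy)-3-{2,6-bis(methoxymethoxy)-4-[(triisopropylsilyl)oxy]phenyl}propanoate | COC(=O)[C@H](OC(C)=O)Cc1c(OCOC)cc(O[Si](C(C)C)(C(C)C)C(C)C)cc1OCOC
F8 | step 5 | (3R)-7-[(triisopropylsilyl)oxy]-3,4-dihydro-2H-chromene-2,3,5-triol (anomeric mixture) | OC1Oc2cc(O[Si](C(C)C)(C(C)C)C(C)C)cc(O)c2C[C@H]1O
F9 | step 5 | (3R)-2-methoxy-7-[(triisopropylsilyl)oxy]-3,4-dihydro-2H-chromene-3,5-diol (anomeric mixture) | COC1Oc2cc(O[Si](C(C)C)(C(C)C)C(C)C)cc(O)c2C[C@H]1O
F10 | step 5 | (3R)-5-(benzyloxy)-2-methoxy-7-[(triisopropylsilyl)oxy]-3,4-dihydro-2H-chromen-3-ol (anomeric mixture) | COC1Oc2cc(O[Si](C(C)C)(C(C)C)C(C)C)cc(OCc3ccccc3)c2C[C@H]1O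
A1 | direct plan | 2,4,6-trihydroxybenzaldehyde | O=Cc1c(O)cc(O)cc1O
A2 | direct plan | 3,5-dihydroxy-4-(hydroxymethyl)phenyl 3,4,5-tris(benzyloxy)benzoate | OCc1c(O)cc(OC(=O)c2cc(OCc3ccccc3)c(OCc3ccccc3)c(OCc3ccccc3)c2)cc1O
A3 | direct plan | (Sa)-1,2,3-tris(benzyloxy)-5-(buta-1,2-dien-1-yl)benzene | [H]C(c1cc(OCc2ccccc2)c(OCc2ccccc2)c(OCc2ccccc2)c1)=[C@]=C([H])C
A4 | direct plan | (2S,3Z)-3-ethylidene-5-hydroxy-2-[3,4,5-tris(benzyloxy)phenyl]-3,4-dihydro-2H-chromen-7-yl 3,4,5-tris(benzyloxy)benzoate | O=C(Oc1cc(O)c2c(c1)O[C@H](c1cc(OCc3ccccc3)c(OCc3ccccc3)c(OCc3ccccc3)c1)/C(=C\C)C2)c1cc(OCc2ccccc2)c(OCc2ccccc2)c(OCc2ccccc2)c1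
A5 | direct plan | (2R)-5-hydroxy-3-oxo-2-[3,4,5-tris(benzyloxy)phenyl]-3,4-dihydro-2H-chromen-7-yl 3,4,5-tris(benzyloxy)benzoate | O=C(Oc1cc(O)c2c(c1)O[C@H](c1cc(OCc3ccccc3)c(OCc3ccccc3)c(OCc3ccccc3)c1)C(=O)C2)c1cc(OCc2ccccc2)c(OCc2ccccc2)c(OCc2ccccc2)c1
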